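**Strategy.** The 5-methyl-γ-butyrolactone ring (O1–C2(=O)–C3–C4–C5) is the skeleton of α-angelica lactone, so the target is cut at the C5–C1′ bond between the fully substituted lactone carbon and the carbinol carbon. A catalytic asymmetric vinylogous Mukaiyama aldol reaction of 2-methyl-5-(trimethylsilyloxy)furan with an achiral C17 furyl dienal forms this most hindered bond, brings in the lactone ring intact as a butenolide and sets both stereocentres (5S,1′R) in one operation. The aldehyde, which already holds both E-trisubstituted alkenes and the 3-furyl group, comes from (2E,6E)-farnesyl acetate by terminal oxidative truncation and copper-catalysed 3-furylmethyl coupling; conjugate reduction of the butenolide ends the route.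

Key step: step 8

Remark: lactone atoms are numbered O1, C2(=O), C3, C4, C5 and the carbinol carbon C1′. The cinchona catalyst of step 8 is assumed to be taken from the pseudoenantiomeric series (quinine- or quinidine-derived) that leads to Si-face attack on the aldehyde.

**Step 1**
Reactants: 1 (2E,6E)-farnesyl acetate
Product: 2 (2E,6E)-10-bromo-11-hydroxy-3,7,11-trimethyldodeca-2,6-dien-1-yl acetate (racemic at C10)
Conditions: NBS (1.1 equiv), THF/H2O, 0 °C
Reagents that add atoms: N-bromosuccinimide (BrN1C(=O)CCC1=O), water (O)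
Why: Terminal-selective bromohydrin formation of a polyprenyl chain in aqueous medium, in which the exposed 10,11-alkene reacts first (the 2,3-alkene is deactivated by the allylic acetate) and water opens the bromonium ion at the tertiary carbon; the new C10 centre is racemic and is destroyed in step 6.

**Step 2**
Reactants: 2 bromohydrin acetate
Product: 3 (2E,6E)-9-(3,3-dimethyloxiran-2-yl)-3,7-dimethylnona-2,6-dien-1-ol (10,11-epoxyfarnesol, racemic)
Conditions: K2CO3, MeOH, rt
Reagents that add atoms: none
Why: Intramolecular Williamson etherification (SN2 closure of the tertiary alkoxide on C–Br) should form the oxirane while the same medium removes the acetate by transesterification; the racemic epoxide centre is removed in step 6.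

**Step 3**
Reactants: 3 10,11-epoxyfarnesol
Product: 5 3-[(3E,7E)-9-chloro-3,7-dimethylnona-3,7-dien-1-yl]-2,2-dimethyloxirane (10,11-epoxyfarnesyl chloride), via allylic mesylate 4 (not isolated)
Conditions: MsCl, LiCl, 2,4,6-collidine, DMF, 0 °C
Reagents that add atoms: methanesulfonyl chloride (CS(=O)(=O)Cl; its atoms stay only in 4), lithium chloride ([Li+].[Cl-])
Why: Mesylation followed by in situ SN2 chloride exchange under nearly neutral conditions should give the primary allylic chloride without allylic transposition, change of alkene geometry or opening of the trisubstituted epoxide.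

**Step 4**
Reactants: 6 furan-3-ylmethanol
Product: 8 3-(chloromethyl)furan, via furan-3-ylmethyl mesylate 7 (not isolated)
Conditions: MsCl, LiCl, 2,4,6-collidine, DMF, 0 °C; used at once
Reagents that add atoms: methanesulfonyl chloride (CS(=O)(=O)Cl; its atoms stay only in 7), lithium chloride ([Li+].[Cl-])
Why: The same mesylation/chloride-exchange sequence (SN2) converts the furylmethyl alcohol into its chloride without the strong acid that would polymerise the furan.

**Step 5**
Reactants: 5 10,11-epoxyfarnesyl chloride; 8 3-(chloromethyl)furan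
Product: 10 3-[(3E,7E)-10-(3,3-dimethyloxiran-2-yl)-4,8-dimethyldeca-3,7-dien-1-yl]furan (racemic), via furan-3-ylmethylmagnesium chloride 9 (not isolated)
Conditions: 8 (1.3 equiv), Mg, THF, 0 °C → rt; then 5, Li2CuCl4 (5 mol %), THF, −20 → 0 °C
Reagents that add atoms: magnesium ([Mg]; held only in 9)
Why: Copper-catalysed sp3–sp3 cross-coupling of a Grignard reagent with a primary allylic chloride (Kochi-type) should occur at the α-carbon with retention of the E geometry, and the hindered trisubstituted epoxide is not opened at this temperature.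

**Step 6**
Reactants: 10 epoxy furan
Product: 11 (4E,8E)-11-(furan-3-yl)-4,8-dimethylundeca-4,8-dienal
Conditions: H5IO6, THF/Et2O, 0 °C
Reagents that add atoms: none
Why: Periodic acid cleaves the epoxide through its vicinal diol (Malaprade-type glycol cleavage) to the aldehyde and acetone, which removes the racemic centre, and periodate does not attack isolated trisubstituted alkenes or the 3-alkylfuran.

**Step 7**
Reactants: 12 α-angelica lactone (5-methylfuran-2(3H)-one)
Product: 13 2-methyl-5-(trimethylsilyloxy)furan
Conditions: TMSCl, Et3N, Et2O, 0 °C → rt; filtration, distillation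
Reagents that add atoms: chlorotrimethylsilane (C[Si](C)(C)Cl)
Why: O-Silylation of the dienolate of the β,γ-unsaturated lactone (silyl dienol ether formation) is driven by aromatisation to the 2-silyloxyfuran.

**Step 8**
Reactants: 11 C17 furyl dienal; 13 2-methyl-5-(trimethylsilyloxy)furan
Product: 15 (S)-5-[(1R,4E,8E)-11-(furan-3-yl)-1-hydroxy-4,8-dimethylundeca-4,8-dien-1-yl]-5-methylfuran-2(5H)-one, via O-trimethylsilyl aldol adduct 14 (not isolated)
Conditions: 13 (1.5 equiv), cinchona-derived thiourea–ammonium carboxylate salt (10 mol %), Et2O, −40 °C; then citric acid, MeOH, 0 °C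
Reagents that add atoms: none
Why: The carboxylate of the catalyst assists Si–O cleavage of 13 to a hydrogen-bonded dienolate ion pair while the thiourea binds the carbonyl oxygen of 11, the dienolate attacks through its γ-carbon (C5), and silyl transfer to the aldolate gives 14, which mild acidic methanolysis should convert into 15. The closest known reaction type is the catalytic asymmetric vinylogous Mukaiyama aldol reaction of 2-silyloxyfurans with aldehydes, which is also known for γ-substituted silyloxyfurans that give fully substituted γ-carbons. No ring is closed: the five-membered lactone ring arrives intact from 13 and only the exocyclic C5–C1′ bond is formed. C1′ (R) is set by the catalyst through Si-face attack on the bound aldehyde, and C5 (S) should follow from an open staggered transition state in which the aldehyde hydrogen lies over the furan ring, the C=O bond is antiperiplanar to the C5–O1 bond (dipole minimisation) and the alkyl chain is antiperiplanar to C4 beside the unsubstituted ring oxygen, so that the Re face of C5 meets the Si face of the aldehyde (unlike topicity). The step needs γ- over α-attack, which the larger HOMO coefficient at C5 and the gain of the conjugated butenolide should secure, and it needs addition without enolisation of the unbranched aldehyde, which the weakly basic ion pair at low temperature should secure; the trisubstituted alkenes and the 3-alkylfuran are spectators.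

**Step 9**
Reactants: 15 butenolide
Product: 16 (S)-5-[(1R,4E,8E)-11-(furan-3-yl)-1-hydroxy-4,8-dimethylundeca-4,8-dien-1-yl]-5-methyldihydrofuran-2(3H)-one (target)
Conditions: Cu(OAc)2·H2O (5 mol %), 1,2-bis(diphenylphosphino)benzene (5 mol %), (EtO)2MeSiH, t-BuOH, toluene, rt
Reagents that add atoms: none
Why: Copper hydride conjugate reduction (Stryker-type, catalytic in copper) should add hydride only to the electron-poor butenolide C=C, with t-BuOH protonating the copper enolate, while the unactivated trisubstituted alkenes, the furan and both stereocentres are not touched.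

**Compound list**
1 | (2E,6E)-3,7,11-trimethyldodeca-2,6,10-trien-1-yl acetate ((2E,6E)-farnesyl acetate) | CC(=O)OC/C=C(\C)CC/C=C(\C)CCC=C(C)C | starting material
2 | (2E,6E)-10-bromo-11-hydroxy-3,7,11-trimethyldodeca-2,6-dien-1-yl acetate (racemic) | CC(=O)OC/C=C(\C)CC/C=C(\C)CCC(Br)C(C)(C)O | intermediate
3 | (2E,6E)-9-(3,3-dimethyloxiran-2-yl)-3,7-dimethylnona-2,6-dien-1-ol (racemic) | OC/C=C(\C)CC/C=C(\C)CCC1OC1(C)C | intermediate
4 | (2E,6E)-9-(3,3-dimethyloxiran-2-yl)-3,7-dimethylnona-2,6-dien-1-yl methanesulfonate (formed in situ) | CS(=O)(=O)OC/C=C(\C)CC/C=C(\C)CCC1OC1(C)C | intermediate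
5 | 3-[(3E,7E)-9-chloro-3,7-dimethylnona-3,7-dien-1-yl]-2,2-dimethyloxirane (racemic) | ClC/C=C(\C)CC/C=C(\C)CCC1OC1(C)C | intermediate
6 | furan-3-ylmethanol | OCc1ccoc1 | starting material
7 | furan-3-ylmethyl methanesulfonate (formed in situ) | CS(=O)(=O)OCc1ccoc1 | intermediate
8 | 3-(chloromethyl)furan | ClCc1ccoc1 | intermediate
9 | (furan-3-ylmethyl)magnesium chloride (formed in situ) | Cl[Mg]Cc1ccoc1 | intermediate
10 | 3-[(3E,7E)-10-(3,3-dimethyloxiran-2-yl)-4,8-dimethyldeca-3,7-dien-1-yl]furan (racemic) | C/C(=C\CCc1ccoc1)CC/C=C(\C)CCC1OC1(C)C | intermediate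
11 | (4E,8E)-11-(furan-3-yl)-4,8-dimethylundeca-4,8-dienal | C/C(=C\CCc1ccoc1)CC/C=C(\C)CCC=O | intermediate
12 | α-angelica lactone (5-methylfuran-2(3H)-one) | CC1=CCC(=O)O1 | starting material
13 | 2-methyl-5-(trimethylsilyloxy)furan | Cc1ccc(O[Si](C)(C)C)o1 | intermediate
14 | (S)-5-[(1R,4E,8E)-11-(furan-3-yl)-4,8-dimethyl-1-(trimethylsilyloxy)undeca-4,8-dien-1-yl]-5-methylfuran-2(5H)-one (formed in situ) | C/C(=C\CCc1ccoc1)CC/C=C(\C)CC[C@@H](O[Si](C)(C)C)[C@]1(C)C=CC(=O)O1 | intermediate
15 | (S)-5-[(1R,4E,8E)-11-(furan-3-yl)-1-hydroxy-4,8-dimethylundeca-4,8-dien-1-yl]-5-methylfuran-2(5H)-one | C/C(=C\CCc1ccoc1)CC/C=C(\C)CC[C@@H](O)[C@]1(C)C=CC(=O)O1 | intermediate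
16 | (S)-5-[(1R,4E,8E)-11-(furan-3-yl)-1-hydroxy-4,8-dimethylundeca-4,8-dien-1-yl]-5-methyldihydrofuran-2(3H)-one (CNP0359258.1) | C/C(=C\CCc1ccoc1)CC/C=C(\C)CC[C@@H](O)[C@]1(C)CCC(=O)O1 | target

**Step count.** Total: 9 steps. Longest linear sequence: 7 steps (1, 2, 3, 5, 6, 8, 9).

**Steps most likely to fail**

Step 8. The aldol union may suffer from poor face discrimination at the prochiral γ-carbon (like instead of unlike approach) or at the aldehyde, from competing α-attack of the dienolate, or from erosion by retro-aldol reaction. The fallback builds the stereodiad from 11 by reagent-controlled epoxidation. Addition of isopropenylmagnesium bromide (THF, −78 °C) to 11 should give racemic (6E,10E)-13-(furan-3-yl)-2,6,10-trimethyltrideca-1,6,10-trien-3-ol F1. Sharpless kinetic resolution (Ti(OiPr)4, D-(−)-DIPT, t-BuOOH, 4 Å MS, CH2Cl2, −20 °C, about half conversion) should epoxidise only the allylic-alcohol alkene of the (R)-enantiomer and give the erythro epoxy alcohol (1R,4E,8E)-11-(furan-3-yl)-4,8-dimethyl-1-[(2S)-2-methyloxiran-2-yl]undeca-4,8-dien-1-ol F2. Opening of the oxirane CH2 by sodium dimethyl malonate (MeOH, 65 °C), with lactonisation of the tertiary alkoxide, should give methyl (5S)-5-[(1R,4E,8E)-11-(furan-3-yl)-1-hydroxy-4,8-dimethylundeca-4,8-dien-1-yl]-5-methyl-2-oxotetrahydrofuran-3-carboxylate F3. Krapcho demethoxycarbonylation (LiCl, wet DMSO, 130 °C) comes back to the route at 16, so steps 8 and 9 are both replaced.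

Step 5. The coupling may give γ-attack (SN2′) at the allylic chloride, Wurtz homocoupling while the Grignard reagent forms, or opening of the epoxide by magnesium halide or cuprate. The fallback replaces the organometallic coupling by a sulfone alkylation that sets out from 8 and 5. Compound 8 with sodium benzenesulfinate (DMF, rt) should give 3-[(phenylsulfonyl)methyl]furan F4. Its lithio derivative (n-BuLi, THF, −78 °C) is alkylated by 5 in a plain SN2 reaction to 3-[(3E,7E)-10-(3,3-dimethyloxiran-2-yl)-4,8-dimethyl-1-(phenylsulfonyl)deca-3,7-dien-1-yl]furan F5. Reductive desulfonylation (Na/Hg, Na2HPO4, MeOH/THF, −20 °C) comes back to the route at 10.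

Step 9. The reduction may be undercut by retro-aldol fragmentation through a copper alkoxide of the free carbinol, or by O-silylation of the carbinol by the hydrosilane. The fallback masks the carbinol first and saturates the alkene by nickel-boride hydrogenation instead of hydride conjugate addition. From 15, TESCl and imidazole (DMF, 0 °C) should give (S)-5-[(1R,4E,8E)-11-(furan-3-yl)-4,8-dimethyl-1-(triethylsilyloxy)undeca-4,8-dien-1-yl]-5-methylfuran-2(5H)-one F6. NiCl2·6H2O/NaBH4 (MeOH/THF, −20 °C) should reduce only the conjugated alkene to (S)-5-[(1R,4E,8E)-11-(furan-3-yl)-4,8-dimethyl-1-(triethylsilyloxy)undeca-4,8-dien-1-yl]-5-methyldihydrofuran-2(3H)-one F7. HF·pyridine (pyridine/THF, 0 °C) comes back to the route at 16.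

**Further compounds**
F1 | step 8 | (6E,10E)-13-(furan-3-yl)-2,6,10-trimethyltrideca-1,6,10-trien-3-ol (racemic) | C/C(=C\CCc1ccoc1)CC/C=C(\C)CCC(O)C(C)=C
F2 | step 8 | (1R,4E,8E)-11-(furan-3-yl)-4,8-dimethyl-1-[(2S)-2-methyloxiran-2-yl]undeca-4,8-dien-1-ol | C/C(=C\CCc1ccoc1)CC/C=C(\C)CC[C@@H](O)[C@]1(C)CO1
F3 | step 8 | methyl (5S)-5-[(1R,4E,8E)-11-(furan-3-yl)-1-hydroxy-4,8-dimethylundeca-4,8-dien-1-yl]-5-methyl-2-oxotetrahydrofuran-3-carboxylate (epimers at C3) | C/C(=C\CCc1ccoc1)CC/C=C(\C)CC[C@@H](O)[C@]1(C)CC(C(=O)OC)C(=O)O1
F4 | step 5 | 3-[(phenylsulfonyl)methyl]furan | O=S(=O)(Cc1ccoc1)c1ccccc1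
F5 | step 5 | 3-[(3E,7E)-10-(3,3-dimethyloxiran-2-yl)-4,8-dimethyl-1-(phenylsulfonyl)deca-3,7-dien-1-yl]furan (diastereomer mixture) | C/C(=C\CC(c1ccoc1)S(=O)(=O)c1ccccc1)CC/C=C(\C)CCC1OC1(C)C
F6 | step 9 | (S)-5-[(1R,4E,8E)-11-(furan-3-yl)-4,8-dimethyl-1-(triethylsilyloxy)undeca-4,8-dien-1-yl]-5-methylfuran-2(5H)-one | C/C(=C\CCc1ccoc1)CC/C=C(\C)CC[C@@H](O[Si](CC)(CC)CC)[C@]1(C)C=CC(=O)O1
F7 | step 9 | (S)-5-[(1R,4E,8E)-11-(furan-3-yl)-4,8-dimethyl-1-(triethylsilyloxy)undeca-4,8-dien-1-yl]-5-methyldihydrofuran-2(3H)-one | C/C(=C\CCc1ccoc1)CC/C=C(\C)CC[C@@H](O[Si](CC)(CC)CC)[C@]1(C)CCC(=O)O1
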